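**Plan**
- Retrosynthesis: cut the cyclobutane (C8–C8', C9–C9') to two molecules of chloranthalactone A; turn C4=C15 back into a C4 ketone; open the transannular cyclopropane bond C1–C3 (enolate alkylation retron); cut ring B at C8=C9 (vinylogous aldol condensation); cut ring A at C4–C5 and C1–C10 (Diels–Alder).
- Enabling feature: the bicyclo[3.1.0]hexane (cyclopropane C1–C2–C3 fused to cyclopentane C1–C3–C4–C5–C10) has the six-carbon perimeter C1–C2–C3–C4–C5–C10. It is a cyclohexane with one extra C1–C3 bond, so ring A can be made as a cyclohexene from a C1–C4 diene and the C5=C10 alkene.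
- Forward: butenolide (bought in as 1) → enal 6; 6 + diene 9 → ring A perimeter; ring B by C8–C9 condensation; ring A redox adjustment; cyclopropane by conjugate reduction/3-exo-tet alkylation; methylenation; photodimerisation.
- Stereochemistry: C5/C10 (trans ring fusion) from the E geometry of 6 through the suprafacial cycloaddition, absolute sense from the chiral Lewis acid; C1 carbinol by α-face hydride delivery; cyclopropane face by SN2 inversion at C1; C8/C9 by α-face, head-to-head [2+2].

Key step: step 5

Remark: atoms carry lindenane numbers (C1–C3 cyclopropane with C2 = CH2, C4 bears C15, C5/C10 ring fusion, C14 = angular methyl, lactone C7/C8/C11/C12); β is the face of C14; tricycles lacking C15 are named as 15-nor-eudesmanolides with the same numbers.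
Remark: the (R)-prolinol-derived oxazaborolidine is assumed to expose the enal face that leads to 10; if the facial sense is the opposite, its antipode is used with nothing else changed.

Step 1
Reactants: 1 4-hydroxy-3-methylfuran-2(5H)-one (3-methyltetronic acid)
Product: 2 4-methyl-5-oxo-2,5-dihydrofuran-3-yl trifluoromethanesulfonate
Conditions: Tf2O, i-Pr2NEt, CH2Cl2, −78 °C
Reagents that add atoms: trifluoromethanesulfonic anhydride, O=S(=O)(OS(=O)(=O)C(F)(F)F)C(F)(F)F
Why: O-sulfonylation of the vinylogous acid (enol triflate formation) should give the β-triflyloxy butenolide as a cross-coupling electrophile; no stereocentre is formed.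

Step 2
Reactants: 2 4-methyl-5-oxo-2,5-dihydrofuran-3-yl trifluoromethanesulfonate; 3 allyltributylstannane
Product: 4 3-methyl-4-(prop-2-en-1-yl)furan-2(5H)-one
Conditions: Pd(PPh3)4 (5 mol %), LiCl, THF, 60 °C
Reagents that add atoms: none
Why: Stille coupling (oxidative addition of zerovalent palladium into the C–OTf bond, allyl transfer from tin assisted by LiCl, reductive elimination) should give the skipped diene 4; no stereocentre is formed.

Step 3
Reactants: 4 3-methyl-4-(prop-2-en-1-yl)furan-2(5H)-one; 5 2-methylprop-2-enal (methacrolein)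
Product: 6 (2E)-2-methyl-4-(4-methyl-5-oxo-2,5-dihydrofuran-3-yl)but-2-enal
Conditions: second-generation Grubbs catalyst (5 mol %), 5 (5 equiv), CH2Cl2, 40 °C
Reagents that add atoms: none
Why: Olefin cross-metathesis of a terminal alkene with methacrolein should give the thermodynamically preferred E trisubstituted enal, and this E geometry is what later fixes the C5/C10 relationship.

Step 4
Reactants: 7 (1E,3E)-buta-1,3-diene-1,4-diyl diacetate
Product: 9 (1E,3E)-1,4-bis[(tert-butyldimethylsilyl)oxy]buta-1,3-diene, via dilithium dienediolate 8 (not isolated)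
Conditions: MeLi (4.2 equiv), THF, −20 °C; then TBSCl, DMPU, −78 → 0 °C
Reagents that add atoms: tert-butyldimethylsilyl chloride, CC(C)(C)[Si](C)(C)Cl
Why: Methyllithium cleavage of both enol acetates should give the lithium enolates with retention of the E,E geometry, and O-silylation then gives the Lewis-acid-tolerant bis(silyl dienol ether) 9.

Step 5
Reactants: 6 (2E)-2-methyl-4-(4-methyl-5-oxo-2,5-dihydrofuran-3-yl)but-2-enal; 9 (1E,3E)-1,4-bis[(tert-butyldimethylsilyl)oxy]buta-1,3-diene
Product: 10 2,5-bis[(tert-butyldimethylsilyl)oxy]-1-methyl-6-[(4-methyl-5-oxo-2,5-dihydrofuran-3-yl)methyl]cyclohex-3-ene-1-carbaldehyde (CHO cis to both silyloxy groups and to H-6; methyl cis to the side chain)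
Conditions: (R)-B-(o-tolyl) oxazaborolidine from (R)-α,α-diphenylprolinol (20 mol %), AlBr3 (16 mol %), CH2Cl2, −78 → −40 °C
Reagents that add atoms: none
Why: Binding of the AlBr3-activated oxazaborolidine to the formyl group lowers the LUMO of the C5=C10 bond of 6, which adds the C1–C4 diene 9 in a concerted, asynchronous, suprafacial [4+2] cycloaddition so that C4–C5 and C1–C10 form in one event. The closest known reaction type is the Diels–Alder reaction of 2-methyl-2-enals with oxygenated dienes under cationic chiral oxazaborolidine catalysis. The one ring closed is the cyclohexene C1–C2–C3–C4–C5–C10, the perimeter of the later bicyclo[3.1.0]hexane, formed in the [4+2] cycloaddition mode. C10 (quaternary) and C5 are set relative to each other by the E geometry of 6 (CHO cis to H5, methyl cis to the C6 side chain, hence the later trans ring fusion) and absolutely by the catalyst, which shields one face of the s-trans enal. C1 and C4 should follow the endo rule but are erased at ene-dione 14, so endo/exo control is not needed, and regiochemistry does not arise because 9 is C2-symmetric. The selectivity needed is for the enal C=C over the formyl C=O and over the butenolide alkene, secured by the Lewis-acid/2-methyl-enal pairing and by the fully substituted, poorly dienophilic lactone alkene.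

Step 6
Reactants: 10 cycloadduct aldehyde
Product: 13 1α,4α-dihydroxy-15-nor-5α-eudesma-2,7(11),8-trien-12,8-olide, via silyl aldol adduct 11 (not isolated), via bis-silyl ether 12 (not isolated)
Conditions: TBSOTf (1.3 equiv), i-Pr2NEt, CH2Cl2, −78 → 0 °C; DBU, rt; aqueous work-up, then HF·pyridine, THF, 0 °C → rt
Reagents that add atoms: none
Why: Intramolecular vinylogous Mukaiyama aldol addition of the in-situ 2-silyloxyfuran (γ-carbon C8) to the neopentyl aldehyde C9, then E1cB loss of silanolate, should close ring B as the γ-ylidene butenolide, trans-fused because C9 and C6 are trans on ring A; the transient C8/C9 centres vanish on elimination and fluoride frees the two carbinols.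

Step 7
Reactants: 13 1α,4α-dihydroxy-15-nor-5α-eudesma-2,7(11),8-trien-12,8-olide
Product: 14 1,4-dioxo-15-nor-5α-eudesma-2,7(11),8-trien-12,8-olide
Conditions: Dess–Martin periodinane (2.5 equiv), NaHCO3, CH2Cl2, 0 °C
Reagents that add atoms: none
Why: Dess–Martin oxidation of both allylic carbinols under buffered, non-enolising conditions should give the ene-dione, which erases the C1 and C4 centres of the cycloaddition and leaves C5 untouched.

Step 8
Reactants: 14 1,4-dioxo-15-nor-5α-eudesma-2,7(11),8-trien-12,8-olide
Product: 15 1β,4β-dihydroxy-15-nor-5α-eudesma-2,7(11),8-trien-12,8-olide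
Conditions: NaBH4, CeCl3·7H2O, MeOH/CH2Cl2, −78 °C
Reagents that add atoms: none
Why: Luche reduction (1,2-selective) should deliver hydride to both carbonyls from the α face, anti to the axial C14 methyl, so that C1 receives the equatorial β-hydroxyl required for the later inversion; the C4 configuration is of no consequence.

Step 9
Reactants: 15 1β,4β-dihydroxy-15-nor-5α-eudesma-2,7(11),8-trien-12,8-olide
Product: 16 1β-hydroxy-4-oxo-15-nor-5α-eudesma-2,7(11),8-trien-12,8-olide
Conditions: TEMPO (10 mol %), PhI(OAc)2 (1.1 equiv), CH2Cl2, 0 °C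
Reagents that add atoms: none
Why: The sterically demanding oxoammonium oxidation should take the C4 carbinol (next to tertiary C5) in preference to the neopentyl C1 carbinol (next to quaternary C10), giving the γ-hydroxy enone; no stereocentre is formed.

Step 10
Reactants: 16 1β-hydroxy-4-oxo-15-nor-5α-eudesma-2,7(11),8-trien-12,8-olide
Product: 17 1β-(methanesulfonyloxy)-4-oxo-15-nor-5α-eudesma-2,7(11),8-trien-12,8-olide
Conditions: MsCl, Et3N, CH2Cl2, −20 °C
Reagents that add atoms: methanesulfonyl chloride, CS(=O)(=O)Cl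
Why: Sulfonylation with retention at C1 should give the γ-mesyloxy enone, whose β (equatorial) leaving group is deactivated towards ionisation by the enone.

Step 11
Reactants: 17 1β-(methanesulfonyloxy)-4-oxo-15-nor-5α-eudesma-2,7(11),8-trien-12,8-olide
Product: 19 4-oxo-15-nor-1αH,3αH,5αH-lindena-7(11),8-dien-12,8-olide, via lithium enolate 18 (not isolated)
Conditions: LiBH(s-Bu)3 (1.05 equiv), THF, −78 → 0 °C; quench cold
Reagents that add atoms: none
Why: Hydride-initiated Michael ring closure: conjugate addition at C2 gives the C3 enolate regiospecifically (C5 is never enolised), and its 3-exo-tet attack on C1 from the α face with inversion should close the C1–C3 bond and place the cyclopropane CH2 on the β face, syn to C14, with H3 fixed α by the cis ring fusion.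

Step 12
Reactants: 19 4-oxo-15-nor-1αH,3αH,5αH-lindena-7(11),8-dien-12,8-olide
Product: 20 chloranthalactone A (1αH,3αH,5αH-lindena-4(15),7(11),8-trien-12,8-olide)
Conditions: Zn, CH2Br2, TiCl4, THF/CH2Cl2, 0 °C → rt
Reagents that add atoms: dibromomethane, BrCBr
Why: Takai–Lombardo methylenation should convert the hindered cyclopropyl ketone into the C4=C15 alkene under non-basic conditions that spare the lactone and the epimerisable C5–H; no stereocentre is formed.

Step 13
Reactants: 20 chloranthalactone A (two molecules)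
Product: 21 target CNP0265879.1 (head-to-head C8–C8'/C9–C9' cyclobutane dimer)
Conditions: hν (Hg lamp, Pyrex filter), degassed hexane/CH2Cl2, rt
Reagents that add atoms: none
Why: Intermolecular [2+2] photocycloaddition of the enol-lactone C8=C9 bonds should go head-to-head (C9–C9' bonding first leaves two allylic, oxygen-stabilised C8 radicals that couple) and on the α face of each monomer, anti to C14 and the β cyclopropane CH2, which sets C8, C9, C8' and C9' in the C2-symmetric array.

**Compound list**
1 | 4-hydroxy-3-methylfuran-2(5H)-one (3-methyltetronic acid) | CC1=C(O)COC1=O | starting material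
2 | 4-methyl-5-oxo-2,5-dihydrofuran-3-yl trifluoromethanesulfonate | CC1=C(OS(=O)(=O)C(F)(F)F)COC1=O | intermediate
3 | allyltributylstannane | CCCC[Sn](CCCC)(CCCC)CC=C | starting material
4 | 3-methyl-4-(prop-2-en-1-yl)furan-2(5H)-one | CC1=C(CC=C)COC1=O | intermediate
5 | 2-methylprop-2-enal (methacrolein) | CC(=C)C=O | starting material
6 | (2E)-2-methyl-4-(4-methyl-5-oxo-2,5-dihydrofuran-3-yl)but-2-enal | O=C/C(C)=C/CC1=C(C)C(=O)OC1 | intermediate
7 | (1E,3E)-buta-1,3-diene-1,4-diyl diacetate | CC(=O)O/C=C/C=C/OC(C)=O | starting material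
8 | dilithium (1E,3E)-buta-1,3-diene-1,4-bis(olate) | [Li+].[Li+].[O-]/C=C/C=C/[O-] | intermediate
9 | (1E,3E)-1,4-bis[(tert-butyldimethylsilyl)oxy]buta-1,3-diene | CC(C)(C)[Si](C)(C)O/C=C/C=C/O[Si](C)(C)C(C)(C)C | intermediate
10 | 2,5-bis[(tert-butyldimethylsilyl)oxy]-1-methyl-6-[(4-methyl-5-oxo-2,5-dihydrofuran-3-yl)methyl]cyclohex-3-ene-1-carbaldehyde, all-cis CHO/2-OSi/5-OSi/H-6 (lindenane C1α-O, C4α-O, 10β-Me, 5α-H) | CC(C)(C)[Si](C)(C)O[C@@H]1C=C[C@H](O[Si](C)(C)C(C)(C)C)[C@@](C=O)(C)[C@H]1CC1=C(C)C(=O)OC1 | intermediate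
11 | 1α,4α,9-tris[(tert-butyldimethylsilyl)oxy]-15-nor-5α-eudesma-2,7(11)-dien-12,8-olide (C8/C9 epimers) | CC(C)(C)[Si](C)(C)O[C@@H]1C=C[C@H](O[Si](C)(C)C(C)(C)C)[C@@]2(C)[C@H]1CC1=C(C)C(=O)OC1C2O[Si](C)(C)C(C)(C)C | intermediate
12 | 1α,4α-bis[(tert-butyldimethylsilyl)oxy]-15-nor-5α-eudesma-2,7(11),8-trien-12,8-olide | CC(C)(C)[Si](C)(C)O[C@@H]1C=C[C@H](O[Si](C)(C)C(C)(C)C)[C@@]2(C)[C@H]1CC1=C(C)C(=O)OC1=C2 | intermediate
13 | 1α,4α-dihydroxy-15-nor-5α-eudesma-2,7(11),8-trien-12,8-olide | O[C@@H]1C=C[C@H](O)[C@@]2(C)[C@H]1CC1=C(C)C(=O)OC1=C2 | intermediate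
14 | 1,4-dioxo-15-nor-5α-eudesma-2,7(11),8-trien-12,8-olide | O=C1C=CC(=O)[C@@]2(C)[C@H]1CC1=C(C)C(=O)OC1=C2 | intermediate
15 | 1β,4β-dihydroxy-15-nor-5α-eudesma-2,7(11),8-trien-12,8-olide | O[C@H]1C=C[C@@H](O)[C@@]2(C)[C@H]1CC1=C(C)C(=O)OC1=C2 | intermediate
16 | 1β-hydroxy-4-oxo-15-nor-5α-eudesma-2,7(11),8-trien-12,8-olide | O=C1C=C[C@@H](O)[C@@]2(C)[C@H]1CC1=C(C)C(=O)OC1=C2 | intermediate
17 | 1β-(methanesulfonyloxy)-4-oxo-15-nor-5α-eudesma-2,7(11),8-trien-12,8-olide | O=C1C=C[C@@H](OS(C)(=O)=O)[C@@]2(C)[C@H]1CC1=C(C)C(=O)OC1=C2 | intermediate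
18 | lithium 3-en-4-olate of 1β-(methanesulfonyloxy)-15-nor-5α-eudesma-7(11),8-dien-12,8-olide | [Li+].[O-]C1=CC[C@@H](OS(C)(=O)=O)[C@@]2(C)[C@H]1CC1=C(C)C(=O)OC1=C2 | intermediate
19 | 4-oxo-15-nor-1αH,3αH,5αH-lindena-7(11),8-dien-12,8-olide | O=C1[C@H]2C[C@H]2[C@@]2(C)[C@H]1CC1=C(C)C(=O)OC1=C2 | intermediate
20 | chloranthalactone A (1αH,3αH,5αH-lindena-4(15),7(11),8-trien-12,8-olide) | C=C1[C@H]2C[C@H]2[C@@]2(C)[C@H]1CC1=C(C)C(=O)OC1=C2 | intermediate
21 | CNP0265879.1, head-to-head [2+2] dimer of 20 | C=C1[C@H]2C[C@H]2[C@@]2(C)[C@H]1CC1=C(C)C(=O)O[C@]13[C@H]2[C@H]1[C@@]2(C)[C@@H]4C[C@@H]4C(=C)[C@@H]2CC2=C(C)C(=O)O[C@@]213 | target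

Total steps: 13. Longest linear sequence: 12 steps (steps 1–3 and 5–13).

**Steps most likely to fail**

Step 5. What may go wrong is slow turnover of the hindered trisubstituted enal, Mukaiyama-type attack of the silyl dienol ether on the activated formyl group, and loss of facial control. Fallback: 6 and 9 would be combined without any Lewis acid (toluene, 110 °C, sealed tube, a trace of 2,6-di-tert-butyl-4-methylphenol), where only the concerted cycloaddition is open. This should give 10 together with its mirror image, the ent-cycloadduct F1. The two would be separated by preparative chromatography on a chiral stationary phase (amylose tris(3,5-dimethylphenylcarbamate)). The fallback sets out from 6 and 9 and comes back at 10.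

Step 11. What may go wrong is hydride attack on the enol lactone, or 1,4-reduction without ring closure. Fallback: enolate formation is separated from the reduction. 17 would be reduced at the enone C=C with [(Ph3P)CuH]6 (wet benzene, rt), which should give the saturated keto mesylate, 1β-(methanesulfonyloxy)-4-oxo-15-nor-5α-eudesma-7(11),8-dien-12,8-olide F2. Kinetic deprotonation at the C3 methylene with LiN(SiMe3)2 (THF, −78 → 0 °C) should then bring about the classical γ-sulfonyloxy ketone to bicyclo[3.1.0]hexan-2-one closure. The fallback sets out from 17 and comes back at 19.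

Step 9. What may go wrong is poor site selectivity between the two secondary allylic carbinols, and over-oxidation back to the ene-dione. Fallback: the two hydroxyls are told apart by silylation instead of oxidation. From 15, TBSCl/imidazole (DMF, 0 °C) should silylate only the less hindered C4 hydroxyl to give the 4β-silyl ether F3. Diethyl chlorophosphate/N-methylimidazole should then convert the C1 hydroxyl into the allylic phosphate F4, which, unlike an allylic mesylate, is stable. HF·pyridine should free the C4 carbinol to give the hydroxy phosphate F5, and Dess–Martin oxidation should give the γ-phosphoryloxy enone F6. F6 would be cyclised with LiBH(s-Bu)3 as in step 11, with phosphate as the leaving group. The fallback sets out from 15 and comes back at 19.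

**Further compounds**
F1 | step 5 | ent-10, mirror image of the cycloadduct aldehyde | CC(C)(C)[Si](C)(C)O[C@H]1C=C[C@@H](O[Si](C)(C)C(C)(C)C)[C@](C=O)(C)[C@@H]1CC1=C(C)C(=O)OC1
F2 | step 11 | 1β-(methanesulfonyloxy)-4-oxo-15-nor-5α-eudesma-7(11),8-dien-12,8-olide | O=C1CC[C@@H](OS(C)(=O)=O)[C@@]2(C)[C@H]1CC1=C(C)C(=O)OC1=C2
F3 | step 9 | 4β-[(tert-butyldimethylsilyl)oxy]-1β-hydroxy-15-nor-5α-eudesma-2,7(11),8-trien-12,8-olide | CC(C)(C)[Si](C)(C)O[C@H]1C=C[C@@H](O)[C@@]2(C)[C@H]1CC1=C(C)C(=O)OC1=C2
F4 | step 9 | 4β-[(tert-butyldimethylsilyl)oxy]-1β-(diethoxyphosphoryloxy)-15-nor-5α-eudesma-2,7(11),8-trien-12,8-olide | CC(C)(C)[Si](C)(C)O[C@H]1C=C[C@@H](OP(=O)(OCC)OCC)[C@@]2(C)[C@H]1CC1=C(C)C(=O)OC1=C2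
F5 | step 9 | 1β-(diethoxyphosphoryloxy)-4β-hydroxy-15-nor-5α-eudesma-2,7(11),8-trien-12,8-olide | O[C@H]1C=C[C@@H](OP(=O)(OCC)OCC)[C@@]2(C)[C@H]1CC1=C(C)C(=O)OC1=C2
F6 | step 9 | 1β-(diethoxyphosphoryloxy)-4-oxo-15-nor-5α-eudesma-2,7(11),8-trien-12,8-olide | O=C1C=C[C@@H](OP(=O)(OCC)OCC)[C@@]2(C)[C@H]1CC1=C(C)C(=O)OC1=C2
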